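## The problem

Morusyunnansin E (27) is a (2S)-flavan: a dihydropyran ring (O1, C2, C3, C4) fused to ring A through C4a and C8a, with a 2,4-dihydroxyphenyl group (ring B) on C2. Ring A carries four substituents in a row: the C4 methylene on C4a, O1 on C8a, an (E)-4-hydroxy-3-methylbut-2-enyl chain on C8 and a methoxyl on C7. The chain therefore sits between two oxygens, a position that electrophilic substitution of a resorcinol ether does not select cleanly. C2 is the only stereocentre. Nothing else in the molecule can direct it, so it must be set by a reagent and then carried or transferred without loss. That is the delicate point: C2 is a benzylic ether carbon on a ring with oxygen ortho and para, so acid ionises the C2–O1 bond, and base does the same through a quinone methide once the ring B phenols are free. The side chain adds a trisubstituted allylic alcohol that tolerates neither hydrogenation nor strong acid, which rules out benzyl ethers and acetals as phenol protecting groups. A short route is possible because the sequence C4a(alkyl)–C8a(O)–C8(alkyl)–C7(OMe), with C5 and C6 unsubstituted, is the pattern of the phenol that a β-substituted vinylketene and a 1-methoxyalkyne form, the phenol oxygen becoming O1.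

## Retrosynthesis

**27 ⇒ 26 (three O–acyl bonds, no skeletal bond).** The three hydroxyls are traced back to the tris(pivalate) 26. Esters are preferred to acetal, benzyl or silyl ethers for a structural reason. An acyloxy group ortho and para to C2 removes the electron release that makes the C2–O1 bond ionisable, and it comes off with hydride at −78 °C, where neither C2 nor the allylic alcohol is at risk. The same ester on the side chain lets one operation finish the synthesis. The forward step must cleave three hindered esters without opening the pyran ring.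

**26 ⇒ 25 ⇒ 24 (O1–C2).** Of the pyran bonds, O1–C2 is the one whose cleavage leads back to a phenol, which is what a vinylketene annulation delivers. Cutting C4–C4a or O1–C8a would require an aryl halide or a free arene position and would waste that oxygen. The precursor 25 is an open-chain phenol carbinol. Closure by SN2 inverts, so 25 must be (R). It comes from the silyl ether 24, because the hydroxyl has to be masked while ketenes are present. The forward reaction must invert cleanly, which the ring B esters are meant to secure, and must close a six-membered ring with a phenol flanked on both sides.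

**24 ⇒ 13 + 19 (C8a–C8, C7–C6, C8a–C4a).** Ring A is taken apart completely into diazo enone 13 and ynol ether 19. Decorating a preformed resorcinol would need separate operations for the C8 chain and the C4a chain. Here both arrive with the ring, the chain between the two oxygens on the alkyne and the C2-bearing chain on the diazo ketone. Neither precursor contains ring A, and the two are of similar size. The forward cascade needs one selectivity, the orientation of the ketene–alkyne [2+2] step, and must tolerate esters, a silyl ether and a trisubstituted alkene.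

**13 ⇒ 11 ⇒ 8 + 9 (C–N2, then the C=C that becomes C4a–C5).** The diazo group is put on the methyl ketone 11 by activation and diazo transfer. The enone is cut at its double bond into alcohol 8, oxidised in the flask, and the commercial ylide 9. Both precursors are simpler by one functional group each, and the forward steps must leave the benzylic silyl ether and the aryl esters untouched.

**8 ⇒ 6 ⇒ 5 ⇒ 2 + 3 ⇒ 1 (C2–C3, the stereocentre).** The primary alcohol comes from the terminal alkene of 6 by hydroboration. The homoallylic carbinol 5 is cut between C2 and C3 into aldehyde 2 and allylboronate 3. An asymmetric allylation sets the configuration in one catalytic step on an aryl aldehyde, whereas a ketone reduction would need two more steps. Aldehyde 2 is the bis(pivalate) of commercial 1.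

**19 ⇒ 16 + 17 ⇒ 15 ⇒ 14 (C(sp)–CH2).** The ynol ether is cut next to the triple bond into allylic chloride 16 and the methoxyacetylide derived from chloroacetal 17. Chloride 16 is the pivalate of 15, which comes from isoprene monoxide 14 by SN2′ opening with chloride. The opening must give the (E)-alkene, and the alkylation must preserve it.

## Roads not taken

**Alternative 1: ortho-quinone methide plus hydroxystyrene.**
- Cut: C3–C4 and O1–C2, dividing the target into the ring A salicyl alcohol A2 and the ring B styrene A3.
- Forward step: a chiral Brønsted acid would dehydrate A2 to its ortho-quinone methide and hold it, through the free 2′-hydroxyl of A3, for an inverse-demand hetero-[4+2] cycloaddition. This gives flavan A1 with C2 set by the catalyst.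
- Merits: the pyran ring and the stereocentre are made together from two aromatic halves. The regiochemistry is unambiguous, since the styrene terminus joins the methide carbon. A1 needs only desilylation, so the route could be three or four steps shorter than the one proposed.
- Weak points:
  - Enantioselective versions of this cycloaddition rely on quinone methides stabilised by an aryl group on the methide carbon. The methide needed here is an unsubstituted CH2 (C4), which is far more reactive and oligomerises, and facial control at the distant styrene carbon is unknown.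
  - A3 is an acid-sensitive, polymerisable styrene.
  - A1 has a free 2′-hydroxyl next to an ionisable C2–O1 bond in an acidic medium, so its enantiomeric purity could erode after the event.
  - A2 still needs the contiguous ring A pattern, which would be built by metalation between the two oxygens, alkylation and hydroxymethylation.
- Comparison: in convergence and step count this road is better. The chosen plan offers in return stereochemical events of known behaviour (allylboration of an aryl aldehyde, SN2 closure at a deactivated benzylic carbon), whereas here the one step that matters would have to be developed.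

**Alternative 2: ring-closing metathesis.**
- Cut: C3=C4 of flav-3-ene A4, made from diene A5, in which ring A carries a vinyl group on C4a and O1 bears the (S)-1-arylallyl group.
- Forward step: a ruthenium alkylidene (second-generation Grubbs catalyst) joins the two vinyl groups with loss of their terminal methylenes.
- Merits: formation of 2H-chromenes in this way is dependable and thermal. The trisubstituted side-chain alkene is too hindered to interfere. Both aromatic rings are brought in ready-made.
- Weak points:
  - The stereocentre must be set when the ring A phenol, flanked by the vinyl group and the side chain, is joined to the ring B allyl unit. That means either substitution at a carbinol that is both allylic and benzylic to a dioxygenated ring, or a branched-selective asymmetric allylic etherification with a 2,6-disubstituted phenol. Neither is secure.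
  - In A4 the C2–O1 bond is benzylic, allylic and part of a 2H-chromene. It can open reversibly by 6π electrocyclic ring opening or ionise to a flavylium ion.
  - C3=C4 must then be saturated without touching the side-chain alkene or hydrogenolysing C2–O1.
  - The methoxymethyl ethers of A4 come off only with acid, which C2 and the allylic alcohol tolerate poorly.
- Comparison: the length is similar, and the ring closure is more predictable than the photochemical cascade of step 10. The regiochemical argument for the benzannulation is not decisive, since ortho-metalation would place the chain at C8 of the ring A component equally well. The chosen plan's advantage is that the stereocentre is exposed in one later operation (step 12) on a deactivated ring, not in three.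

**Alternative 3: gold-catalysed hydroarylation.**
- Cut: C4–C4a. The precursor is aryl propargyl ether A7.
- Forward step: a cationic monovalent gold complex activates the terminal alkyne, and the ring A carbon ortho to oxygen attacks in a 6-endo-dig manner to give flav-3-ene A6.
- Merits: ring A needs no carbon substituent at C4a, so its component is a simple resorcinol-derived ether with one free ortho position. The step is catalytic and atom-economic.
- Weak points:
  - The propargylic C2–O bond of A7 lies next to a 2,4-bis(silyloxy)phenyl ring. π-Acids ionise such ethers, which would racemise or cleave the substrate.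
  - 5-exo closure and reaction of the side-chain alkene with the activated alkyne can compete.
  - Making A7 as one enantiomer again requires substitution at a doubly activated carbinol.
  - A6 has the chromene liabilities of A4 and needs the same chemoselective reduction.
- Comparison: this is the shortest access to the ring system on paper, and the chosen plan cannot match the economy of its ring A component. The chosen plan offers instead a stereocentre that is never allylic, propargylic or attached to an electron-rich ring at any stage where a bond to it is made or broken.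

Key step: step 10

## Route

Remark: flavan numbering (O1, C2–C4, C4a, C5–C8, C8a; ring B primed) is used for the target and its precursors; pivaloyl = 2,2-dimethylpropanoyl. The (R)-phosphoric acid of step 2 is assumed to direct allyl transfer to the Re face of 2, as it does for other aryl aldehydes.

Step 1
Reactants: 1 2,4-dihydroxybenzaldehyde
Product: 2 2,4-bis(pivaloyloxy)benzaldehyde
Conditions: PivCl, Et3N, DMAP (cat.), CH2Cl2, 0 °C to rt
Reagents that add atoms: pivaloyl chloride, CC(C)(C)C(=O)Cl
Why: DMAP-catalysed esterification of both phenols; the hydrogen-bonded 2-hydroxyl is slower but is driven over by excess acid chloride. The esters make ring B electron-poor for every later event at the benzylic carbon.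

Step 2
Reactants: 2 2,4-bis(pivaloyloxy)benzaldehyde; 3 allylboronic acid pinacol ester
Product: 5 (R)-1-[2,4-bis(pivaloyloxy)phenyl]but-3-en-1-ol, via pinacol borate 4 (not isolated)
Conditions: (R)-3,3′-bis(2,4,6-triisopropylphenyl)-1,1′-binaphthyl-2,2′-diyl hydrogen phosphate (5 mol %), toluene, −30 °C; aq. NaHCO3 work-up
Reagents that add atoms: none
Why: Chiral phosphoric acid-catalysed allylboration through a chair transition state in which the acid binds a boronate oxygen and the formyl hydrogen; the (R)-acid directs allyl transfer to the Re face of aryl aldehydes, which gives the (R)-carbinol and sets the only stereocentre of the route. Borate 4 is hydrolysed on work-up.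

Step 3
Reactants: 5 (R)-1-[2,4-bis(pivaloyloxy)phenyl]but-3-en-1-ol
Product: 6 (R)-1-[2,4-bis(pivaloyloxy)phenyl]-1-(triethylsilyloxy)but-3-ene
Conditions: Et3SiOTf, 2,6-lutidine, CH2Cl2, −78 °C
Reagents that add atoms: triethylsilyl trifluoromethanesulfonate, CC[Si](CC)(CC)OS(=O)(=O)C(F)(F)F
Why: Silylation of a secondary alcohol with a silyl triflate and a hindered base; the non-nucleophilic, cold conditions avoid migration of the neighbouring 2′-pivaloyl group to the benzylic oxygen.

Step 4
Reactants: 6 (R)-1-[2,4-bis(pivaloyloxy)phenyl]-1-(triethylsilyloxy)but-3-ene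
Product: 8 (R)-4-[2,4-bis(pivaloyloxy)phenyl]-4-(triethylsilyloxy)butan-1-ol, via B-alkyl-9-borabicyclononane 7 (not isolated)
Conditions: 9-borabicyclo[3.3.1]nonane (9-BBN), THF, 0 °C to rt; then 30% H2O2, pH 7 phosphate buffer, 0 °C to rt
Reagents that add atoms: hydrogen peroxide, OO
Why: Anti-Markovnikov hydroboration of the terminal alkene and oxidation of the C–B bond; buffered peroxide spares the aryl esters and the silyl ether, and the stereocentre is not involved.

Step 5
Reactants: 8 (R)-4-[2,4-bis(pivaloyloxy)phenyl]-4-(triethylsilyloxy)butan-1-ol; 9 1-(triphenylphosphoranylidene)propan-2-one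
Product: 11 (R,E)-7-[2,4-bis(pivaloyloxy)phenyl]-7-(triethylsilyloxy)hept-3-en-2-one, via aldehyde 10 (not isolated)
Conditions: Dess–Martin periodinane, 9 (excess), CH2Cl2, rt (one pot)
Reagents that add atoms: none
Why: Dess–Martin oxidation in the presence of a stabilised ylide, so that aldehyde 10 is trapped as it forms in a Wittig reaction; the acetonyl ylide gives the (E)-enone, and the excess ylide buffers the acetic acid released.

Step 6
Reactants: 11 (R,E)-7-[2,4-bis(pivaloyloxy)phenyl]-7-(triethylsilyloxy)hept-3-en-2-one
Product: 13 (R,E)-1-diazo-7-[2,4-bis(pivaloyloxy)phenyl]-7-(triethylsilyloxy)hept-3-en-2-one, via trifluoroacetyl ketone 12 (not isolated)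
Conditions: LiN(SiMe3)2, THF, −78 °C; CF3CO2CH2CF3, −78 °C; aq. NH4Cl work-up; then MsN3, Et3N, H2O, MeCN, rt
Reagents that add atoms: methanesulfonyl azide, CS(=O)(=O)N=[N+]=[N-]
Why: Detrifluoroacetylative diazo transfer: kinetic deprotonation at the methyl group, Claisen trifluoroacetylation to 12, then transfer of N2 from the sulfonyl azide with loss of the trifluoroacetyl group. The pivalates should tolerate the brief exposure to the amide base at −78 °C.

Step 7
Reactants: 14 isoprene monoxide (2-methyl-2-vinyloxirane, racemic)
Product: 15 (E)-4-chloro-2-methylbut-2-en-1-ol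
Conditions: TiCl4, CH2Cl2, −85 °C; aqueous work-up
Reagents that add atoms: titanium tetrachloride, Cl[Ti](Cl)(Cl)Cl
Why: Lewis acid-mediated SN2′ opening of a vinyl epoxide: the titanium-bound oxygen leaves as chloride is delivered to the vinyl terminus, a reaction known to favour the (E)-allylic alcohol.

Step 8
Reactants: 15 (E)-4-chloro-2-methylbut-2-en-1-ol
Product: 16 (E)-4-chloro-2-methylbut-2-en-1-yl pivalate
Conditions: PivCl, pyridine, CH2Cl2, 0 °C
Reagents that add atoms: pivaloyl chloride, CC(C)(C)C(=O)Cl
Why: Acylation of a primary allylic alcohol, run cold and briefly so that the allylic chloride does not quaternise the base.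

Step 9
Reactants: 16 (E)-4-chloro-2-methylbut-2-en-1-yl pivalate; 17 chloroacetaldehyde dimethyl acetal
Product: 19 (E)-6-methoxy-2-methylhex-2-en-5-yn-1-yl pivalate, via lithium methoxyacetylide 18 (not isolated)
Conditions: 17, LiNEt2 (3 equiv), THF, 0 °C; then 16, DMPU, −78 °C to 0 °C
Reagents that add atoms: none
Why: Two eliminations and a deprotonation convert the chloroacetal into lithium methoxyacetylide 18, which displaces the primary allylic chloride by SN2 in the presence of a dipolar cosolvent. SN2′ attack would have to occur at a fully substituted alkene carbon, so the (E)-alkene should be preserved; the hindered pivalate is expected to resist the acetylide.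

Step 10
Reactants: 13 (R,E)-1-diazo-7-[2,4-bis(pivaloyloxy)phenyl]-7-(triethylsilyloxy)hept-3-en-2-one; 19 (E)-6-methoxy-2-methylhex-2-en-5-yn-1-yl pivalate
Product: 24 6-[(R)-3-[2,4-bis(pivaloyloxy)phenyl]-3-(triethylsilyloxy)propyl]-3-methoxy-2-[(E)-3-methyl-4-(pivaloyloxy)but-2-en-1-yl]phenol, via vinylketene 20 (not isolated), via cyclobutenone 21 (not isolated), via dienylketene 22 (not isolated), via cyclohexadienone 23 (not isolated)
Conditions: 19 (1.5 equiv), hν (300 nm, Pyrex), degassed CH2Cl2, rt; then toluene, 80 °C
Reagents that add atoms: none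
Why: This is the Danheiser benzannulation in its diazo ketone variant with an alkoxyalkyne. Light expels N2 from 13 and the alkenyl group migrates (photochemical Wolff rearrangement) to give vinylketene 20. The ketene adds across the ynol ether in a [2+2] cycloaddition whose orientation is set by polarisation: the nucleophilic carbon of 19 that bears the side chain bonds to the ketene carbonyl carbon (C8–C8a) and the methoxy-bearing carbon to the ketene α-carbon (C7–C6), giving cyclobutenone 21. 4π electrocyclic opening of 21 gives dienylketene 22, and ring A closes by 6π electrocyclisation between the ketene carbon and the chain-bearing alkene terminus (C8a–C4a) to cyclohexadienone 23, which tautomerises to phenol 24; warming in toluene completes the conversion of any remaining 21. No stereocentre is created in 24, because the sp3 centres of 21 and 23 are transient and C2 lies four atoms from the nearest reacting carbon. The one selectivity required is the orientation of the [2+2] step, which the methoxy group secures; preference for the ynol ether over the trisubstituted alkene follows from the far higher nucleophilicity of the alkyne. Irradiation through Pyrex is chosen because the diazo enone absorbs there while aryl esters are expected to be transparent, and the basic clean-up often used after such annulations is omitted on account of the esters.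

Step 11
Reactants: 24 6-[(R)-3-[2,4-bis(pivaloyloxy)phenyl]-3-(triethylsilyloxy)propyl]-3-methoxy-2-[(E)-3-methyl-4-(pivaloyloxy)but-2-en-1-yl]phenol
Product: 25 6-[(R)-3-[2,4-bis(pivaloyloxy)phenyl]-3-hydroxypropyl]-3-methoxy-2-[(E)-3-methyl-4-(pivaloyloxy)but-2-en-1-yl]phenol
Conditions: HF·pyridine, pyridine, THF, 0 °C to rt
Reagents that add atoms: none
Why: Buffered fluoride cleavage of the secondary triethylsilyl ether; the alcohol, not the alkoxide, is released, so the 2′-pivaloyl group has no occasion to migrate. The electron-poor ring B keeps the free benzylic alcohol from ionising.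

Step 12
Reactants: 25 6-[(R)-3-[2,4-bis(pivaloyloxy)phenyl]-3-hydroxypropyl]-3-methoxy-2-[(E)-3-methyl-4-(pivaloyloxy)but-2-en-1-yl]phenol
Product: 26 (S)-2-[2,4-bis(pivaloyloxy)phenyl]-7-methoxy-8-[(E)-3-methyl-4-(pivaloyloxy)but-2-en-1-yl]chroman
Conditions: PPh3, DIAD, THF (dilute), 0 °C to rt
Reagents that add atoms: none
Why: Intramolecular Mitsunobu etherification: the benzylic alcohol is activated as its oxyphosphonium ion and displaced by the ring A phenoxide in a 6-exo-tet SN2 reaction, so the (R)-carbinol becomes the (2S)-flavan with inversion. The two acyloxy groups on ring B disfavour the ionisation that would erode the configuration.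

Step 13
Reactants: 26 (S)-2-[2,4-bis(pivaloyloxy)phenyl]-7-methoxy-8-[(E)-3-methyl-4-(pivaloyloxy)but-2-en-1-yl]chroman
Product: 27 morusyunnansin E, (S)-4-[8-[(E)-4-hydroxy-3-methylbut-2-en-1-yl]-7-methoxychroman-2-yl]benzene-1,3-diol
Conditions: i-Bu2AlH (excess), CH2Cl2, −78 °C; MeOH, then aq. sodium potassium tartrate
Reagents that add atoms: none
Why: Reductive cleavage of the three pivalates by hydride at low temperature; no acid, prolonged base or hydrogen is involved, so C2, the allylic alcohol and the alkene should be preserved.

## Compound list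

1 | 2,4-dihydroxybenzaldehyde | O=Cc1ccc(O)cc1O | starting material
2 | 2,4-bis(pivaloyloxy)benzaldehyde | O=Cc1ccc(OC(=O)C(C)(C)C)cc1OC(=O)C(C)(C)C | intermediate
3 | allylboronic acid pinacol ester | C=CCB1OC(C)(C)C(C)(C)O1 | starting material
4 | 2-{(R)-1-[2,4-bis(pivaloyloxy)phenyl]but-3-en-1-yloxy}-4,4,5,5-tetramethyl-1,3,2-dioxaborolane | C=CC[C@@H](OB1OC(C)(C)C(C)(C)O1)c1ccc(OC(=O)C(C)(C)C)cc1OC(=O)C(C)(C)C | intermediate
5 | (R)-1-[2,4-bis(pivaloyloxy)phenyl]but-3-en-1-ol | C=CC[C@@H](O)c1ccc(OC(=O)C(C)(C)C)cc1OC(=O)C(C)(C)C | intermediate
6 | (R)-1-[2,4-bis(pivaloyloxy)phenyl]-1-(triethylsilyloxy)but-3-ene | C=CC[C@@H](O[Si](CC)(CC)CC)c1ccc(OC(=O)C(C)(C)C)cc1OC(=O)C(C)(C)C | intermediate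
7 | 9-{(R)-4-[2,4-bis(pivaloyloxy)phenyl]-4-(triethylsilyloxy)butyl}-9-borabicyclo[3.3.1]nonane | B1(CCC[C@@H](O[Si](CC)(CC)CC)c2ccc(OC(=O)C(C)(C)C)cc2OC(=O)C(C)(C)C)C2CCCC1CCC2 | intermediate
8 | (R)-4-[2,4-bis(pivaloyloxy)phenyl]-4-(triethylsilyloxy)butan-1-ol | OCCC[C@@H](O[Si](CC)(CC)CC)c1ccc(OC(=O)C(C)(C)C)cc1OC(=O)C(C)(C)C | intermediate
9 | 1-(triphenylphosphoranylidene)propan-2-one | CC(=O)C=P(c1ccccc1)(c1ccccc1)c1ccccc1 | starting material
10 | (R)-4-[2,4-bis(pivaloyloxy)phenyl]-4-(triethylsilyloxy)butanal | O=CCC[C@@H](O[Si](CC)(CC)CC)c1ccc(OC(=O)C(C)(C)C)cc1OC(=O)C(C)(C)C | intermediate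
11 | (R,E)-7-[2,4-bis(pivaloyloxy)phenyl]-7-(triethylsilyloxy)hept-3-en-2-one | CC(=O)/C=C/CC[C@@H](O[Si](CC)(CC)CC)c1ccc(OC(=O)C(C)(C)C)cc1OC(=O)C(C)(C)C | intermediate
12 | (R,E)-9-[2,4-bis(pivaloyloxy)phenyl]-1,1,1-trifluoro-9-(triethylsilyloxy)non-5-ene-2,4-dione | O=C(CC(=O)/C=C/CC[C@@H](O[Si](CC)(CC)CC)c1ccc(OC(=O)C(C)(C)C)cc1OC(=O)C(C)(C)C)C(F)(F)F | intermediate
13 | (R,E)-1-diazo-7-[2,4-bis(pivaloyloxy)phenyl]-7-(triethylsilyloxy)hept-3-en-2-one | [N-]=[N+]=CC(=O)/C=C/CC[C@@H](O[Si](CC)(CC)CC)c1ccc(OC(=O)C(C)(C)C)cc1OC(=O)C(C)(C)C | intermediate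
14 | isoprene monoxide (2-methyl-2-vinyloxirane, racemic) | CC1(C=C)CO1 | starting material
15 | (E)-4-chloro-2-methylbut-2-en-1-ol | ClC/C=C(\C)CO | intermediate
16 | (E)-4-chloro-2-methylbut-2-en-1-yl pivalate | ClC/C=C(\C)COC(=O)C(C)(C)C | intermediate
17 | chloroacetaldehyde dimethyl acetal | COC(CCl)OC | starting material
18 | lithium methoxyacetylide | [Li]C#COC | intermediate
19 | (E)-6-methoxy-2-methylhex-2-en-5-yn-1-yl pivalate | COC#CC/C=C(\C)COC(=O)C(C)(C)C | intermediate
20 | (R,E)-7-[2,4-bis(pivaloyloxy)phenyl]-7-(triethylsilyloxy)hepta-1,3-dien-1-one (vinylketene) | O=C=C/C=C/CC[C@@H](O[Si](CC)(CC)CC)c1ccc(OC(=O)C(C)(C)C)cc1OC(=O)C(C)(C)C | intermediate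
21 | 3-methoxy-2-[(E)-3-methyl-4-(pivaloyloxy)but-2-en-1-yl]-4-{(R,E)-5-[2,4-bis(pivaloyloxy)phenyl]-5-(triethylsilyloxy)pent-1-en-1-yl}cyclobut-2-en-1-one (both C4 epimers) | COC1=C(C/C=C(\C)COC(=O)C(C)(C)C)C(=O)C1/C=C/CC[C@@H](O[Si](CC)(CC)CC)c1ccc(OC(=O)C(C)(C)C)cc1OC(=O)C(C)(C)C | intermediate
22 | (R,3E,5E)-9-[2,4-bis(pivaloyloxy)phenyl]-3-methoxy-2-[(E)-3-methyl-4-(pivaloyloxy)but-2-en-1-yl]-9-(triethylsilyloxy)nona-1,3,5-trien-1-one (dienylketene, C2 and C5 cis across C3=C4) | O=C=C(C/C=C(\C)COC(=O)C(C)(C)C)/C(OC)=C\C=C\CC[C@@H](O[Si](CC)(CC)CC)c1ccc(OC(=O)C(C)(C)C)cc1OC(=O)C(C)(C)C | intermediate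
23 | 6-{(R)-3-[2,4-bis(pivaloyloxy)phenyl]-3-(triethylsilyloxy)propyl}-3-methoxy-2-[(E)-3-methyl-4-(pivaloyloxy)but-2-en-1-yl]cyclohexa-2,4-dien-1-one (both C6 epimers) | COC1=C(C/C=C(\C)COC(=O)C(C)(C)C)C(=O)C(CC[C@@H](O[Si](CC)(CC)CC)c2ccc(OC(=O)C(C)(C)C)cc2OC(=O)C(C)(C)C)C=C1 | intermediate
24 | 6-[(R)-3-[2,4-bis(pivaloyloxy)phenyl]-3-(triethylsilyloxy)propyl]-3-methoxy-2-[(E)-3-methyl-4-(pivaloyloxy)but-2-en-1-yl]phenol | COc1ccc(CC[C@@H](O[Si](CC)(CC)CC)c2ccc(OC(=O)C(C)(C)C)cc2OC(=O)C(C)(C)C)c(O)c1C/C=C(\C)COC(=O)C(C)(C)C | intermediate
25 | 6-[(R)-3-[2,4-bis(pivaloyloxy)phenyl]-3-hydroxypropyl]-3-methoxy-2-[(E)-3-methyl-4-(pivaloyloxy)but-2-en-1-yl]phenol | COc1ccc(CC[C@@H](O)c2ccc(OC(=O)C(C)(C)C)cc2OC(=O)C(C)(C)C)c(O)c1C/C=C(\C)COC(=O)C(C)(C)C | intermediate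
26 | (S)-2-[2,4-bis(pivaloyloxy)phenyl]-7-methoxy-8-[(E)-3-methyl-4-(pivaloyloxy)but-2-en-1-yl]chroman | COc1ccc2c(c1C/C=C(\C)COC(=O)C(C)(C)C)O[C@H](c1ccc(OC(=O)C(C)(C)C)cc1OC(=O)C(C)(C)C)CC2 | intermediate
27 | morusyunnansin E, (S)-4-[8-[(E)-4-hydroxy-3-methylbut-2-en-1-yl]-7-methoxychroman-2-yl]benzene-1,3-diol | COc1ccc2c(c1C/C=C(\C)CO)O[C@H](c1ccc(O)cc1O)CC2 | target

## Step count and least certain steps

Total: 13 steps. Longest linear sequence: 10 steps (steps 1–6 and 10–13 from 1). The ynol ether branch is 3 steps (7–9).

**Step 10 (key step).** The vinylketene may be lost to dimerisation, or may acylate the product phenol, faster than it is captured by a hindered ynol ether that cannot be used in large excess. The skipped enynol ether may also degrade under irradiation, and the basic clean-up that normally rescues O-acylated phenol is closed by the pivalates.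
Fallback, from 13 to 24, with the side chain finished after the annulation:
- Lithium methoxyacetylide 18 (from 17) is alkylated with allyl bromide to give 1-methoxypent-4-en-1-yne F1, a small ynol ether that can be used in several-fold excess.
- Irradiation of 13 with F1 as in step 10 should give 2-allyl-6-{(R)-3-[2,4-bis(pivaloyloxy)phenyl]-3-(triethylsilyloxy)propyl}-3-methoxyphenol F2.
- Cross-metathesis of F2 with methacrolein (second-generation Hoveyda–Grubbs catalyst) should give the (E)-enal (E)-4-(3-{(R)-3-[2,4-bis(pivaloyloxy)phenyl]-3-(triethylsilyloxy)propyl}-2-hydroxy-6-methoxyphenyl)-2-methylbut-2-enal F3.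
- Luche reduction (NaBH4, CeCl3·7H2O) gives the allylic alcohol 6-{(R)-3-[2,4-bis(pivaloyloxy)phenyl]-3-(triethylsilyloxy)propyl}-2-[(E)-4-hydroxy-3-methylbut-2-en-1-yl]-3-methoxyphenol F4.
- Pivaloylation of the primary hydroxyl in preference to the flanked phenol returns to 24.

**Step 12.** The activated benzylic oxyphosphonium ion may ionise, which would erode the configuration, or eliminate to the styrene. Closure may also be slow because the phenol is flanked by two substituents and is weakly acidic.
Fallback, from 24 to 26, with activation separated from displacement: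
- The phenol of 24 is silylated (t-BuMe2SiOTf, 2,6-lutidine) to its tert-butyldimethylsilyl ether F5.
- The triethylsilyl ether is removed as in step 11 to give the (R)-alcohol F6.
- Mesylation at low temperature gives the (R)-methanesulfonate F7, without touching the stereocentre.
- CsF in DMF frees the phenoxide, which displaces the mesylate with inversion to give 26.

**Step 9.** Residual amide or the methoxide formed alongside 18 may attack the pivalate or the allylic chloride, and base may isomerise the skipped enyne to a conjugated allenyl or enynyl ether.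
Fallback, from 15 to 19, with alkylation before esterification: the lithium alkoxide of 15 (n-BuLi, −78 °C) is alkylated with 18 to give (E)-6-methoxy-2-methylhex-2-en-5-yn-1-ol F8. Acylation with pivalic anhydride, Et3N and DMAP then gives 19.

**Step 2.** The ortho pivaloyloxy group may disturb the fit of the aldehyde in the catalyst pocket and lower facial selectivity.
Fallback, from 2 to 5: Brown allylboration with (+)-B-allyldiisopinocampheylborane (the reagent from (−)-α-pinene, which adds to the Re face of aryl aldehydes) at −78 °C, with an amino alcohol work-up in place of the oxidative one. This fallback makes no new compound (F0).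

**Step 6.** Deprotonation at the γ-methylene may compete, or the enolate may attack an aryl ester, and the diazo transfer may be incomplete.
Fallback, from 8 to 13, with the diazo group brought in by the olefination: 8 is oxidised to 10, which is isolated this time. It is then condensed with diethyl (3-diazo-2-oxopropyl)phosphonate F9 (prepared from diethylphosphonoacetic acid through its acid chloride and diazomethane) in a Horner–Wadsworth–Emmons reaction under Masamune–Roush conditions (LiCl, i-Pr2NEt, MeCN), which gives 13 directly.

## Further compounds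

F1 | step 10 | 1-methoxypent-4-en-1-yne | COC#CCC=C
F2 | step 10 | 2-allyl-6-{(R)-3-[2,4-bis(pivaloyloxy)phenyl]-3-(triethylsilyloxy)propyl}-3-methoxyphenol | COc1ccc(CC[C@@H](O[Si](CC)(CC)CC)c2ccc(OC(=O)C(C)(C)C)cc2OC(=O)C(C)(C)C)c(O)c1CC=C
F3 | step 10 | (E)-4-(3-{(R)-3-[2,4-bis(pivaloyloxy)phenyl]-3-(triethylsilyloxy)propyl}-2-hydroxy-6-methoxyphenyl)-2-methylbut-2-enal | COc1ccc(CC[C@@H](O[Si](CC)(CC)CC)c2ccc(OC(=O)C(C)(C)C)cc2OC(=O)C(C)(C)C)c(O)c1C/C=C(\C)C=O
F4 | step 10 | 6-{(R)-3-[2,4-bis(pivaloyloxy)phenyl]-3-(triethylsilyloxy)propyl}-2-[(E)-4-hydroxy-3-methylbut-2-en-1-yl]-3-methoxyphenol | COc1ccc(CC[C@@H](O[Si](CC)(CC)CC)c2ccc(OC(=O)C(C)(C)C)cc2OC(=O)C(C)(C)C)c(O)c1C/C=C(\C)CO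
F5 | step 12 | tert-butyldimethylsilyl ether of 24 | COc1ccc(CC[C@@H](O[Si](CC)(CC)CC)c2ccc(OC(=O)C(C)(C)C)cc2OC(=O)C(C)(C)C)c(O[Si](C)(C)C(C)(C)C)c1C/C=C(\C)COC(=O)C(C)(C)C
F6 | step 12 | (R)-alcohol from F5 (triethylsilyl group removed) | COc1ccc(CC[C@@H](O)c2ccc(OC(=O)C(C)(C)C)cc2OC(=O)C(C)(C)C)c(O[Si](C)(C)C(C)(C)C)c1C/C=C(\C)COC(=O)C(C)(C)C
F7 | step 12 | (R)-methanesulfonate of F6 | COc1ccc(CC[C@@H](OS(C)(=O)=O)c2ccc(OC(=O)C(C)(C)C)cc2OC(=O)C(C)(C)C)c(O[Si](C)(C)C(C)(C)C)c1C/C=C(\C)COC(=O)C(C)(C)C
F8 | step 9 | (E)-6-methoxy-2-methylhex-2-en-5-yn-1-ol | COC#CC/C=C(\C)CO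
F0 | step 2 | none | none
F9 | step 6 | diethyl (3-diazo-2-oxopropyl)phosphonate | CCOP(=O)(OCC)CC(=O)C=[N+]=[N-]
A1 | alternative 1 | (S)-5-(tert-butyldimethylsilyloxy)-2-{8-[(E)-4-(tert-butyldimethylsilyloxy)-3-methylbut-2-en-1-yl]-7-methoxychroman-2-yl}phenol | COc1ccc2c(c1C/C=C(\C)CO[Si](C)(C)C(C)(C)C)O[C@H](c1ccc(O[Si](C)(C)C(C)(C)C)cc1O)CC2
A2 | alternative 1 | 6-[(E)-4-(tert-butyldimethylsilyloxy)-3-methylbut-2-en-1-yl]-2-(hydroxymethyl)-5-methoxyphenol | COc1ccc(CO)c(O)c1C/C=C(\C)CO[Si](C)(C)C(C)(C)C
A3 | alternative 1 | 5-(tert-butyldimethylsilyloxy)-2-vinylphenol | C=Cc1ccc(O[Si](C)(C)C(C)(C)C)cc1O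
A4 | alternative 2 | (S)-2-[2,4-bis(methoxymethoxy)phenyl]-8-[(E)-4-(tert-butyldimethylsilyloxy)-3-methylbut-2-en-1-yl]-7-methoxy-2H-chromene | COc1ccc2c(c1C/C=C(\C)CO[Si](C)(C)C(C)(C)C)O[C@H](c1ccc(OCOC)cc1OCOC)C=C2
A5 | alternative 2 | (S)-1-[2,4-bis(methoxymethoxy)phenyl]allyl ether of 2-[(E)-4-(tert-butyldimethylsilyloxy)-3-methylbut-2-en-1-yl]-3-methoxy-6-vinylphenol | COc1ccc(C=C)c(O[C@@H](C=C)c2ccc(OCOC)cc2OCOC)c1C/C=C(\C)CO[Si](C)(C)C(C)(C)C
A6 | alternative 3 | (S)-2-[2,4-bis(tert-butyldimethylsilyloxy)phenyl]-8-[(E)-4-(tert-butyldimethylsilyloxy)-3-methylbut-2-en-1-yl]-7-methoxy-2H-chromene | COc1ccc2c(c1C/C=C(\C)CO[Si](C)(C)C(C)(C)C)O[C@H](c1ccc(O[Si](C)(C)C(C)(C)C)cc1O[Si](C)(C)C(C)(C)C)C=C2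
A7 | alternative 3 | (S)-1-[2,4-bis(tert-butyldimethylsilyloxy)phenyl]prop-2-yn-1-yl ether of 2-[(E)-4-(tert-butyldimethylsilyloxy)-3-methylbut-2-en-1-yl]-3-methoxyphenol | COc1cccc(O[C@@H](C#C)c2ccc(O[Si](C)(C)C(C)(C)C)cc2O[Si](C)(C)C(C)(C)C)c1C/C=C(\C)CO[Si](C)(C)C(C)(C)C
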